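**Retrosynthetic overview**
1. Target 16 (a tridepside) comes from global hydrogenolysis of the tribenzyl-protected tridepside 15.
2. 15 is cut at the ring B–ring C ester into the ring A–B acid 11 and benzyl orsellinate 13.
3. 11 comes from oxidation of aldehyde 10, which is cut at the ring A–ring B ester into ring A acid 8 and orcylaldehyde 1 (its CHO is the latent CO2H of ring B).
4. 8 comes from formylation and oxidation of arene 5, which comes from Dakin oxidation and O-methylation of dibenzyl orcylaldehyde 2, made from 1.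
5. No ring is formed: rings A and B come from 1, ring C from orsellinic acid 12, and they are joined in the order A, then A–B, then A–B–C.

Assumption: the target has no stereocentre or stereogenic axis, so no stereocontrol is needed; 1 and 12 are taken as commercially available.

**Route**

Step 1
Reactants: 1 2,4-dihydroxy-6-methylbenzaldehyde
Product: 2 2,4-bis(benzyloxy)-6-methylbenzaldehyde
Conditions: BnBr (2.4 equiv), K2CO3 (3 equiv), DMF, 60 °C
Reagents that add atoms: benzyl bromide, BrCc1ccccc1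
Why: Williamson ether synthesis protects both phenols as benzyl ethers that are removed together at the end.

Step 2
Reactants: 2 2,4-bis(benzyloxy)-6-methylbenzaldehyde
Product: 4 2,4-bis(benzyloxy)-6-methylphenol, via aryl formate 3 (not isolated)
Conditions: mCPBA (1.3 equiv), CH2Cl2, 0 °C to rt; aq Na2SO3/NaHCO3 wash; then K2CO3 (0.2 equiv), MeOH, rt
Reagents that add atoms: mCPBA (3-chloroperoxybenzoic acid), OOC(=O)c1cccc(Cl)c1
Why: Baeyer–Villiger (Dakin-type) oxidation, in which the electron-rich 2,4-dialkoxyaryl group migrates in preference to hydride and the formate is then methanolysed to the phenol.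

Step 3
Reactants: 4 2,4-bis(benzyloxy)-6-methylphenol
Product: 5 1,5-bis(benzyloxy)-2-methoxy-3-methylbenzene
Conditions: MeI (1.5 equiv), K2CO3 (2 equiv), DMF, rt
Reagents that add atoms: iodomethane, CI
Why: Williamson O-methylation of the only free phenol installs the ring A methoxy group next to the methyl group.

Step 4
Reactants: 5 1,5-bis(benzyloxy)-2-methoxy-3-methylbenzene
Product: 7 2,4-bis(benzyloxy)-5-methoxy-6-methylbenzaldehyde, via aryl iminium chloride 6 (not isolated)
Conditions: POCl3 (1.5 equiv), DMF, 0 °C to 60 °C; then ice/H2O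
Reagents that add atoms: N,N-dimethylformamide, CN(C)C=O; water, O
Why: Vilsmeier–Haack formylation goes to the ring position para to one benzyloxy group and ortho to the other (next to the methyl) rather than the more crowded site between the two benzyloxy groups, as with 3,5-dialkoxytoluenes.

Step 5
Reactants: 7 2,4-bis(benzyloxy)-5-methoxy-6-methylbenzaldehyde
Product: 8 2,4-bis(benzyloxy)-5-methoxy-6-methylbenzoic acid
Conditions: NaClO2, NaH2PO4, 2-methylbut-2-ene, t-BuOH/THF/H2O, rt
Reagents that add atoms: sodium chlorite, [Na+].[O-]Cl=O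
Why: Pinnick (Lindgren) oxidation converts the hindered aldehyde to the acid, and the alkene scavenger stops HOCl from chlorinating the electron-rich ring.

Step 6
Reactants: 8 2,4-bis(benzyloxy)-5-methoxy-6-methylbenzoic acid; 1 2,4-dihydroxy-6-methylbenzaldehyde
Product: 10 4-formyl-3-hydroxy-5-methylphenyl 2,4-bis(benzyloxy)-5-methoxy-6-methylbenzoate, via mixed trifluoroacetic anhydride 9 (not isolated)
Conditions: TFAA (3 equiv), toluene/CH2Cl2, rt
Reagents that add atoms: none
Why: Mixed-anhydride (trifluoroacetic anhydride) esterification acylates only the 4-OH of 1, because the 2-OH is hindered and locked in a hydrogen bond to the formyl group.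

Step 7
Reactants: 10 4-formyl-3-hydroxy-5-methylphenyl 2,4-bis(benzyloxy)-5-methoxy-6-methylbenzoate
Product: 11 4-{[2,4-bis(benzyloxy)-5-methoxy-6-methylbenzoyl]oxy}-2-hydroxy-6-methylbenzoic acid
Conditions: NaClO2, NaH2PO4, 2-methylbut-2-ene, t-BuOH/THF/H2O, rt
Reagents that add atoms: sodium chlorite, [Na+].[O-]Cl=O
Why: Pinnick oxidation at about pH 4 turns the salicylaldehyde into the salicylic acid without touching the aryl ester or the benzyl ethers.

Step 8
Reactants: 12 2,4-dihydroxy-6-methylbenzoic acid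
Product: 13 benzyl 2,4-dihydroxy-6-methylbenzoate
Conditions: BnBr (1.05 equiv), KHCO3 (1.1 equiv), DMF, rt
Reagents that add atoms: benzyl bromide, BrCc1ccccc1
Why: Carboxylate O-alkylation with a weak base is chemoselective for the acid over the phenols and is mild enough to avoid decarboxylation.

Step 9
Reactants: 11 4-{[2,4-bis(benzyloxy)-5-methoxy-6-methylbenzoyl]oxy}-2-hydroxy-6-methylbenzoic acid; 13 benzyl 2,4-dihydroxy-6-methylbenzoate
Product: 15 benzyl 4-[(4-{[2,4-bis(benzyloxy)-5-methoxy-6-methylbenzoyl]oxy}-2-hydroxy-6-methylbenzoyl)oxy]-2-hydroxy-6-methylbenzoate, via O-acylisourea 14 (not isolated)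
Conditions: DCC (N,N'-dicyclohexylcarbodiimide, 1.1 equiv), DMAP (4-(dimethylamino)pyridine, 0.1 equiv), CH2Cl2, 0 °C to rt
Reagents that add atoms: none
Why: Steglich esterification joins the activated acid to the free 4-OH of 13, while both hydrogen-bonded ortho hydroxyls (on 11 and on 13) are too unreactive to compete.

Step 10
Reactants: 15 benzyl 4-[(4-{[2,4-bis(benzyloxy)-5-methoxy-6-methylbenzoyl]oxy}-2-hydroxy-6-methylbenzoyl)oxy]-2-hydroxy-6-methylbenzoate
Product: 16 4-[(4-{[2,4-dihydroxy-5-methoxy-6-methylbenzoyl]oxy}-2-hydroxy-6-methylbenzoyl)oxy]-2-hydroxy-6-methylbenzoic acid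
Conditions: H2 (1 atm), 10% Pd/C (palladium metal on carbon), EtOAc, rt
Reagents that add atoms: none
Why: Catalytic hydrogenolysis cleaves the two benzyl ethers and the benzyl ester in one operation and leaves both depside aryl ester links intact.

**Compound list**

1 | 2,4-dihydroxy-6-methylbenzaldehyde (orcylaldehyde) | Cc1cc(O)cc(O)c1C=O | starting material
2 | 2,4-bis(benzyloxy)-6-methylbenzaldehyde | Cc1cc(OCc2ccccc2)cc(OCc2ccccc2)c1C=O | intermediate
3 | 2,4-bis(benzyloxy)-6-methylphenyl formate (not isolated) | Cc1cc(OCc2ccccc2)cc(OCc2ccccc2)c1OC=O | intermediate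
4 | 2,4-bis(benzyloxy)-6-methylphenol | Cc1cc(OCc2ccccc2)cc(OCc2ccccc2)c1O | intermediate
5 | 1,5-bis(benzyloxy)-2-methoxy-3-methylbenzene | COc1c(C)cc(OCc2ccccc2)cc1OCc1ccccc1 | intermediate
6 | N-{[2,4-bis(benzyloxy)-5-methoxy-6-methylphenyl]methylidene}-N-methylmethanaminium chloride (not isolated) | C[N+](C)=Cc1c(C)c(OC)c(OCc2ccccc2)cc1OCc1ccccc1.[Cl-] | intermediate
7 | 2,4-bis(benzyloxy)-5-methoxy-6-methylbenzaldehyde | COc1c(C)c(C=O)c(OCc2ccccc2)cc1OCc1ccccc1 | intermediate
8 | 2,4-bis(benzyloxy)-5-methoxy-6-methylbenzoic acid | COc1c(C)c(C(=O)O)c(OCc2ccccc2)cc1OCc1ccccc1 | intermediate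
9 | 2,4-bis(benzyloxy)-5-methoxy-6-methylbenzoic trifluoroacetic anhydride (not isolated) | COc1c(C)c(C(=O)OC(=O)C(F)(F)F)c(OCc2ccccc2)cc1OCc1ccccc1 | intermediate
10 | 4-formyl-3-hydroxy-5-methylphenyl 2,4-bis(benzyloxy)-5-methoxy-6-methylbenzoate | COc1c(OCc2ccccc2)cc(OCc2ccccc2)c(C(=O)Oc2cc(C)c(C=O)c(O)c2)c1C | intermediate
11 | 4-{[2,4-bis(benzyloxy)-5-methoxy-6-methylbenzoyl]oxy}-2-hydroxy-6-methylbenzoic acid | COc1c(OCc2ccccc2)cc(OCc2ccccc2)c(C(=O)Oc2cc(C)c(C(=O)O)c(O)c2)c1C | intermediate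
12 | 2,4-dihydroxy-6-methylbenzoic acid (orsellinic acid) | Cc1cc(O)cc(O)c1C(=O)O | starting material
13 | benzyl 2,4-dihydroxy-6-methylbenzoate (benzyl orsellinate) | Cc1cc(O)cc(O)c1C(=O)OCc1ccccc1 | intermediate
14 | O-acylisourea from 11 and DCC, N,N'-dicyclohexylcarbamimidic anhydride of acid 11 (not isolated) | COc1c(OCc2ccccc2)cc(OCc2ccccc2)c(C(=O)Oc2cc(C)c(C(=O)OC(=NC3CCCCC3)NC3CCCCC3)c(O)c2)c1C | intermediate
15 | benzyl 4-[(4-{[2,4-bis(benzyloxy)-5-methoxy-6-methylbenzoyl]oxy}-2-hydroxy-6-methylbenzoyl)oxy]-2-hydroxy-6-methylbenzoate | COc1c(OCc2ccccc2)cc(OCc2ccccc2)c(C(=O)Oc2cc(C)c(C(=O)Oc3cc(C)c(C(=O)OCc4ccccc4)c(O)c3)c(O)c2)c1C | intermediate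
16 | 4-[(4-{[2,4-dihydroxy-5-methoxy-6-methylbenzoyl]oxy}-2-hydroxy-6-methylbenzoyl)oxy]-2-hydroxy-6-methylbenzoic acid (5-O-methylhiascic acid, CNP0327242.0) | COc1c(O)cc(O)c(C(=O)Oc2cc(C)c(C(=O)Oc3cc(C)c(C(=O)O)c(O)c3)c(O)c2)c1C | target

**Totals and risks**

Total step count: 10. Longest linear sequence: 9 steps (steps 1–7, 9 and 10); step 8 is a one-step side branch.

The three steps most likely to fail are steps 4, 7 and 9.

Step 4 (Vilsmeier formylation of 5) may give the wrong regioisomer or lose a benzyl ether under the acidic, warm conditions. The fallback sets out from 5 and comes back to the route at 8, bypassing 7 and step 5. NBS in MeCN at 0 °C brominates para to a benzyloxy group and gives 1,5-bis(benzyloxy)-2-bromo-4-methoxy-3-methylbenzene F1. Bromine–lithium exchange with n-BuLi in THF at −78 °C gives [2,4-bis(benzyloxy)-5-methoxy-6-methylphenyl]lithium F2, which is quenched with CO2 and acidified with aq HCl to give acid 8.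

Step 7 (Pinnick oxidation of the free-phenol, doubly ortho-substituted aldehyde 10) may be sluggish or chlorinate ring B. The fallback sets out from 8 (with ring B brought in from 12) and comes back at 11, replacing steps 6 and 7 so that ring B is carried at the acid oxidation level throughout. Acid 12 with allyl bromide and KHCO3 in DMF gives prop-2-en-1-yl 2,4-dihydroxy-6-methylbenzoate F3. TFAA coupling of 8 (through mixed anhydride 9) with F3 gives prop-2-en-1-yl 4-{[2,4-bis(benzyloxy)-5-methoxy-6-methylbenzoyl]oxy}-2-hydroxy-6-methylbenzoate F4. Deallylation with Pd(PPh3)4 (zerovalent palladium) and N-methylaniline in THF at rt then gives 11 without disturbing the benzyl ethers or the depside link.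

Step 9 (carbodiimide coupling of the ortho-hydroxy acid 11) may suffer from self-condensation or N-acylurea formation. The fallback sets out from 10 and comes back at the target 16, masking the ring B phenol first. BnBr and K2CO3 in DMF give 3-(benzyloxy)-4-formyl-5-methylphenyl 2,4-bis(benzyloxy)-5-methoxy-6-methylbenzoate F5. Pinnick oxidation gives 2-(benzyloxy)-4-{[2,4-bis(benzyloxy)-5-methoxy-6-methylbenzoyl]oxy}-6-methylbenzoic acid F6. DCC/DMAP activation gives the O-acylisourea of F6 F7 (not isolated), which acylates 13 to give benzyl 4-[(2-(benzyloxy)-4-{[2,4-bis(benzyloxy)-5-methoxy-6-methylbenzoyl]oxy}-6-methylbenzoyl)oxy]-2-hydroxy-6-methylbenzoate F8. Hydrogenolysis (H2, Pd/C, EtOAc) of all four benzyl groups then gives 16.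

**Further compounds**

F1 | step 4 | 1,5-bis(benzyloxy)-2-bromo-4-methoxy-3-methylbenzene | COc1c(C)c(Br)c(OCc2ccccc2)cc1OCc1ccccc1
F2 | step 4 | [2,4-bis(benzyloxy)-5-methoxy-6-methylphenyl]lithium | [Li]c1c(C)c(OC)c(OCc2ccccc2)cc1OCc1ccccc1
F3 | step 7 | prop-2-en-1-yl 2,4-dihydroxy-6-methylbenzoate | Cc1cc(O)cc(O)c1C(=O)OCC=C
F4 | step 7 | prop-2-en-1-yl 4-{[2,4-bis(benzyloxy)-5-methoxy-6-methylbenzoyl]oxy}-2-hydroxy-6-methylbenzoate | COc1c(OCc2ccccc2)cc(OCc2ccccc2)c(C(=O)Oc2cc(C)c(C(=O)OCC=C)c(O)c2)c1C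
F5 | step 9 | 3-(benzyloxy)-4-formyl-5-methylphenyl 2,4-bis(benzyloxy)-5-methoxy-6-methylbenzoate | COc1c(OCc2ccccc2)cc(OCc2ccccc2)c(C(=O)Oc2cc(C)c(C=O)c(OCc3ccccc3)c2)c1C
F6 | step 9 | 2-(benzyloxy)-4-{[2,4-bis(benzyloxy)-5-methoxy-6-methylbenzoyl]oxy}-6-methylbenzoic acid | COc1c(OCc2ccccc2)cc(OCc2ccccc2)c(C(=O)Oc2cc(C)c(C(=O)O)c(OCc3ccccc3)c2)c1C
F7 | step 9 | O-acylisourea from F6 and DCC | COc1c(OCc2ccccc2)cc(OCc2ccccc2)c(C(=O)Oc2cc(C)c(C(=O)OC(=NC3CCCCC3)NC3CCCCC3)c(OCc3ccccc3)c2)c1C
F8 | step 9 | benzyl 4-[(2-(benzyloxy)-4-{[2,4-bis(benzyloxy)-5-methoxy-6-methylbenzoyl]oxy}-6-methylbenzoyl)oxy]-2-hydroxy-6-methylbenzoate | COc1c(OCc2ccccc2)cc(OCc2ccccc2)c(C(=O)Oc2cc(C)c(C(=O)Oc3cc(C)c(C(=O)OCc4ccccc4)c(O)c3)c(OCc3ccccc3)c2)c1C
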